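**Plan**

- Target numbering (furo[3,4-c]furan-1-one): C1 (C=O), O2, C3 (guaiacyl), C3a, C4 (CH2), O5, C6 (catechol), C6a. The three phenols are carried as benzyl ethers.
- Retrosynthesis: cut the lactone bond C1–O2 and the ring-fusion bond C3a–C6a and rejoin C3a to C1 (retro-Wolff), which gives a monocyclic 3-diazo-oxan-4-one. Then cut C3–C3a (aldol) and C6–C6a plus O5–C4 (hetero-Diels–Alder of a siloxydiene with the catechol aldehyde).
- Enabling feature: the oxolane ring O5–C6–C6a–C3a–C4 carries the carbonyl C1 on C6a next to C3a. It is therefore the Wolff ring-contraction product of a six-membered oxan-4-one in which C1 still sits in the ring between C6a and C3a. The hydroxyl on C3 is γ to C1 and can capture the ketene.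
- Forward order: oxanone ring (step 1), C3–C3a bond with the second aryl group (step 2), diazo transfer, then ring contraction forms the oxolane and the lactone ring in one operation, then debenzylation.
- Stereochemistry: C6 from the chiral titanium catalyst; C3a and C3 from a thermodynamically controlled anti aldol relayed from C6; C3a migrates with retention; C6a from the obligatory cis ring fusion.

Key step: step 6

Assumption: the (S)-BINOL–Ti(OiPr)4 catalyst is taken to deliver the diene to the si face of the aryl aldehyde, as in related titanium–BINOL carbonyl additions; if the sense proved opposite, (R)-BINOL would be used.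

**Step 1**
Reactants: 1 3,4-bis(benzyloxy)benzaldehyde; 2 (E)-1-methoxy-3-(trimethylsilyloxy)buta-1,3-diene (Danishefsky's diene)
Product: 4 (S)-2-[3,4-bis(benzyloxy)phenyl]-2,3-dihydro-4H-pyran-4-one, via silyl aldol adduct 3 (not isolated)
Conditions: (S)-BINOL (20 mol %), Ti(OiPr)4 (10 mol %), 4 Å MS, Et2O, −20 °C; then CF3CO2H (cat.), CH2Cl2, 0 °C
Reagents that add atoms: none
Why: The titanium–BINOL-catalysed Mukaiyama aldol addition of the siloxydiene to the si face of the aldehyde, followed by acid-induced ring closure with loss of methanol (Keck variant of the Danishefsky hetero-Diels–Alder reaction), should set C2 of the pyranone (later C6 of the target) as S.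

**Step 2**
Reactants: 4 (S)-2-[3,4-bis(benzyloxy)phenyl]-2,3-dihydro-4H-pyran-4-one; 5 4-(benzyloxy)-3-methoxybenzaldehyde
Product: 7 (2S,5R)-2-[3,4-bis(benzyloxy)phenyl]-5-{(S)-[4-(benzyloxy)-3-methoxyphenyl](hydroxy)methyl}oxan-4-one, via lithium enolate 6 (not isolated)
Conditions: Li[HB(sBu)3] (L-Selectride, 1.0 equiv), THF, −78 °C; then 5 (1.0 equiv), −78 → −20 °C; AcOH, −78 °C
Reagents that add atoms: none
Why: Conjugate hydride addition to the vinylogous ester gives the regiodefined C4=C5 enolate, which adds to the aldehyde through a Zimmerman–Traxler chair (ring E-enolate, hence anti), and warming should let the lithium aldolate equilibrate by retro-aldol/aldol to the chelate whose C5 side chain is equatorial and trans to the C2 aryl group (reductive aldol reaction under thermodynamic control).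

**Step 3**
Reactants: 7 (2S,5R)-2-[3,4-bis(benzyloxy)phenyl]-5-{(S)-[4-(benzyloxy)-3-methoxyphenyl](hydroxy)methyl}oxan-4-one
Product: 8 (2S,5R)-2-[3,4-bis(benzyloxy)phenyl]-5-{(S)-[4-(benzyloxy)-3-methoxyphenyl][(triethylsilyl)oxy]methyl}oxan-4-one
Conditions: Et3SiCl, imidazole, DMF, 0 °C → rt
Reagents that add atoms: chlorotriethylsilane, CC[Si](Cl)(CC)CC
Why: Imidazole-assisted silylation of the secondary benzylic alcohol should block retro-aldol cleavage and dehydration during the base-mediated diazo transfer.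

**Step 4**
Reactants: 8 (2S,5R)-2-[3,4-bis(benzyloxy)phenyl]-5-{(S)-[4-(benzyloxy)-3-methoxyphenyl][(triethylsilyl)oxy]methyl}oxan-4-one
Product: 10 (2R,5R)-2-[3,4-bis(benzyloxy)phenyl]-5-{(S)-[4-(benzyloxy)-3-methoxyphenyl][(triethylsilyl)oxy]methyl}-3-diazooxan-4-one, via trifluoroacetyl ketone 9 (not isolated)
Conditions: LiN(SiMe3)2, THF, −78 °C; CF3CO2CH2CF3, −78 °C; aq NH4Cl; then MeSO2N3, Et3N, H2O (1 equiv), MeCN, rt
Reagents that add atoms: methanesulfonyl azide, CS(=O)(=O)N=[N+]=[N-]; 2,2,2-trifluoroethyl trifluoroacetate, O=C(OCC(F)(F)F)C(F)(F)F (its trifluoroacetyl group stays in 9 only)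
Why: Kinetic deprotonation at the only α-methylene (C3; C5 is a hindered methine), Claisen trifluoroacetylation and detrifluoroacetylative diazo transfer (Danheiser modification of the Regitz reaction) should place the diazo group at C3 without touching a stereocentre (the C2 descriptor changes from S to R only because the diazo carbon outranks the aryl group).

**Step 5**
Reactants: 10 (2R,5R)-2-[3,4-bis(benzyloxy)phenyl]-5-{(S)-[4-(benzyloxy)-3-methoxyphenyl][(triethylsilyl)oxy]methyl}-3-diazooxan-4-one
Product: 11 (2R,5R)-2-[3,4-bis(benzyloxy)phenyl]-5-{(S)-[4-(benzyloxy)-3-methoxyphenyl](hydroxy)methyl}-3-diazooxan-4-one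
Conditions: Bu4NF, AcOH (1:1), THF, 0 °C
Reagents that add atoms: none
Why: Buffered fluoride should cleave the triethylsilyl ether while the acetic acid keeps the medium too weakly basic for retro-aldol cleavage and too weakly acidic to protonate the diazo ketone.

**Step 6**
Reactants: 11 (2R,5R)-2-[3,4-bis(benzyloxy)phenyl]-5-{(S)-[4-(benzyloxy)-3-methoxyphenyl](hydroxy)methyl}-3-diazooxan-4-one
Product: 13 (3S,3aR,6S,6aS)-6-[3,4-bis(benzyloxy)phenyl]-3-[4-(benzyloxy)-3-methoxyphenyl]tetrahydro-1H,3H-furo[3,4-c]furan-1-one, via hydroxy ketene 12 (not isolated)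
Conditions: hν (365 nm), MeCN (dry, degassed, 0.005 M), 20 °C
Reagents that add atoms: none
Why: Excitation of the cyclic diazo ketone, which is locked s-Z, should expel N2 with concerted 1,2-shift of C5 from the carbonyl carbon to the diazo carbon (photochemical Wolff rearrangement), so that the six-membered oxanone contracts to the oxolane and the former ketone carbon becomes an exocyclic ketene on the future C6a. The closest known reaction type is the Wolff ring contraction of 2-diazocycloalkanones and diazo pyranones with capture of the ketene by an alcohol. The oxolane ring is closed by the 1,2-shift itself (ring contraction, no cyclisation mode), and the lactone ring by 5-exo-dig addition of the C3 hydroxyl to the ketene C=O followed by C-protonation of the lactone enol. C3a migrates with retention and C6 and C3 are not touched, while C6a is fixed by the substrate, because a bicyclo[3.3.0] lactone can only be cis-fused and the enol is therefore protonated on the convex face. The step needs the Wolff shift to beat 1,2-hydride shift from the benzylic C2–H and intramolecular to beat intermolecular ketene capture; the concerted photochemical pathway, the aprotic solvent and high dilution should secure both.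

**Step 7**
Reactants: 13 (3S,3aR,6S,6aS)-6-[3,4-bis(benzyloxy)phenyl]-3-[4-(benzyloxy)-3-methoxyphenyl]tetrahydro-1H,3H-furo[3,4-c]furan-1-one
Product: 14 (3S,3aR,6S,6aS)-6-(3,4-dihydroxyphenyl)-3-(4-hydroxy-3-methoxyphenyl)tetrahydro-1H,3H-furo[3,4-c]furan-1-one
Conditions: H2 (1 atm), Pd/C (10 %), EtOAc–THF, rt, stopped after uptake of three equivalents
Reagents that add atoms: none
Why: Hydrogenolysis of the three aryl benzyl ethers over palladium under neutral conditions should be faster than cleavage of the secondary benzylic C–O bonds of the lactone and the oxolane, and it avoids the base that would turn the para-hydroxybenzyl lactone into a quinone methide.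

**Compound list**

1 | 3,4-bis(benzyloxy)benzaldehyde | O=Cc1ccc(OCc2ccccc2)c(OCc2ccccc2)c1 | starting material
2 | (E)-1-methoxy-3-(trimethylsilyloxy)buta-1,3-diene | CO/C=C/C(=C)O[Si](C)(C)C | starting material
3 | (S,E)-5-[3,4-bis(benzyloxy)phenyl]-1-methoxy-5-(trimethylsilyloxy)pent-1-en-3-one | CO/C=C/C(=O)C[C@H](O[Si](C)(C)C)c1ccc(OCc2ccccc2)c(OCc2ccccc2)c1 | intermediate (not isolated)
4 | (S)-2-[3,4-bis(benzyloxy)phenyl]-2,3-dihydro-4H-pyran-4-one | O=C1C=CO[C@H](c2ccc(OCc3ccccc3)c(OCc3ccccc3)c2)C1 | intermediate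
5 | 4-(benzyloxy)-3-methoxybenzaldehyde | COc1cc(C=O)ccc1OCc1ccccc1 | starting material
6 | lithium (S)-2-[3,4-bis(benzyloxy)phenyl]-3,6-dihydro-2H-pyran-4-olate | [Li]OC1=CCO[C@H](c2ccc(OCc3ccccc3)c(OCc3ccccc3)c2)C1 | intermediate (not isolated)
7 | (2S,5R)-2-[3,4-bis(benzyloxy)phenyl]-5-{(S)-[4-(benzyloxy)-3-methoxyphenyl](hydroxy)methyl}oxan-4-one (2,5-trans, anti aldol) | COc1cc([C@@H](O)[C@H]2CO[C@H](c3ccc(OCc4ccccc4)c(OCc4ccccc4)c3)CC2=O)ccc1OCc1ccccc1 | intermediate
8 | (2S,5R)-2-[3,4-bis(benzyloxy)phenyl]-5-{(S)-[4-(benzyloxy)-3-methoxyphenyl][(triethylsilyl)oxy]methyl}oxan-4-one | COc1cc([C@@H](O[Si](CC)(CC)CC)[C@H]2CO[C@H](c3ccc(OCc4ccccc4)c(OCc4ccccc4)c3)CC2=O)ccc1OCc1ccccc1 | intermediate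
9 | (2S,5R)-2-[3,4-bis(benzyloxy)phenyl]-5-{(S)-[4-(benzyloxy)-3-methoxyphenyl][(triethylsilyl)oxy]methyl}-3-(trifluoroacetyl)oxan-4-one (C3 enolised, not defined) | COc1cc([C@@H](O[Si](CC)(CC)CC)[C@H]2CO[C@H](c3ccc(OCc4ccccc4)c(OCc4ccccc4)c3)C(C(=O)C(F)(F)F)C2=O)ccc1OCc1ccccc1 | intermediate (not isolated)
10 | (2R,5R)-2-[3,4-bis(benzyloxy)phenyl]-5-{(S)-[4-(benzyloxy)-3-methoxyphenyl][(triethylsilyl)oxy]methyl}-3-diazooxan-4-one | COc1cc([C@@H](O[Si](CC)(CC)CC)[C@H]2CO[C@H](c3ccc(OCc4ccccc4)c(OCc4ccccc4)c3)C(=[N+]=[N-])C2=O)ccc1OCc1ccccc1 | intermediate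
11 | (2R,5R)-2-[3,4-bis(benzyloxy)phenyl]-5-{(S)-[4-(benzyloxy)-3-methoxyphenyl](hydroxy)methyl}-3-diazooxan-4-one | COc1cc([C@@H](O)[C@H]2CO[C@H](c3ccc(OCc4ccccc4)c(OCc4ccccc4)c3)C(=[N+]=[N-])C2=O)ccc1OCc1ccccc1 | intermediate
12 | (2R,4R)-2-[3,4-bis(benzyloxy)phenyl]-4-{(S)-[4-(benzyloxy)-3-methoxyphenyl](hydroxy)methyl}-3-(oxomethylidene)oxolane | COc1cc([C@@H](O)[C@H]2CO[C@H](c3ccc(OCc4ccccc4)c(OCc4ccccc4)c3)C2=C=O)ccc1OCc1ccccc1 | intermediate (not isolated)
13 | (3S,3aR,6S,6aS)-6-[3,4-bis(benzyloxy)phenyl]-3-[4-(benzyloxy)-3-methoxyphenyl]tetrahydro-1H,3H-furo[3,4-c]furan-1-one | COc1cc([C@H]2OC(=O)[C@H]3[C@@H]2CO[C@@H]3c2ccc(OCc4ccccc4)c(OCc4ccccc4)c2)ccc1OCc1ccccc1 | intermediate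
14 | (3S,3aR,6S,6aS)-6-(3,4-dihydroxyphenyl)-3-(4-hydroxy-3-methoxyphenyl)tetrahydro-1H,3H-furo[3,4-c]furan-1-one | COc1cc([C@H]2OC(=O)[C@H]3[C@@H]2CO[C@@H]3c2ccc(O)c(O)c2)ccc1O | target

**Totals**

Total step count: 7. Longest linear sequence: 7 steps (1 → 14).

**Steps most likely to fail**

Step 2. The aldolate may not equilibrate fully, so that the kinetic adduct of axial attack (side chain cis to the C2 aryl group) or the syn adducts persist. The fallback sets out from 7 obtained as a diastereomer mixture and comes back at 7 as one diastereomer. The mixture is dehydrated (MeSO2Cl, Et3N, CH2Cl2, 0 °C; then DBU), which converges all isomers on (S,E)-2-[3,4-bis(benzyloxy)phenyl]-5-[4-(benzyloxy)-3-methoxybenzylidene]oxan-4-one F1. Copper-catalysed enantioselective conjugate borylation (CuCl, NaOtBu, Josiphos-type bisphosphine of the sense that gives the (S)-boronate, B2pin2, MeOH, THF, rt) then sets the benzylic centre under catalyst control, and axial protonation of the resulting enolate at C5 should give (2S,5S)-2-[3,4-bis(benzyloxy)phenyl]-5-{(S)-[4-(benzyloxy)-3-methoxyphenyl](4,4,5,5-tetramethyl-1,3,2-dioxaborolan-2-yl)methyl}oxan-4-one F2 with the side chain equatorial (same spatial arrangement as in 7). Oxidation with NaBO3·4H2O (THF–H2O), which proceeds with retention, returns 7.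

Step 6. The hindered secondary hydroxyl may capture the ketene too slowly, leaving it open to dimerisation or capture by adventitious water. The fallback sets out from silyl ether 10 and comes back at 13. Irradiation of 10 in methanol (365 nm, 20 °C) should intercept the Wolff ketene at once by solvent and give the ring-contracted esters methyl (2S,3S,4R)-2-[3,4-bis(benzyloxy)phenyl]-4-{(S)-[4-(benzyloxy)-3-methoxyphenyl][(triethylsilyl)oxy]methyl}oxolane-3-carboxylate F3 (3,4-cis) and its C3 epimer, the (2S,3R,4R)-ester F4 (3,4-trans). Bu4NF followed by DBU in THF removes the silyl group and epimerises the ester α-centre; only the cis isomer can lactonise, so both esters should funnel into 13.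

Step 7. Over-reduction may occur: hydrogenolysis of the benzylic C3–O2 lactone bond or the C6–O5 ether bond once the para-phenols are free. The fallback sets out from 13 and comes back at 14 and makes no new compound: BCl3 with pentamethylbenzene as benzyl cation scavenger, CH2Cl2, −78 °C, then MeOH, should cleave the three aryl benzyl ethers without hydrogen.

**Further compounds**

F1 | step 2 | (S,E)-2-[3,4-bis(benzyloxy)phenyl]-5-[4-(benzyloxy)-3-methoxybenzylidene]oxan-4-one | COc1cc(/C=C2\CO[C@H](c3ccc(OCc4ccccc4)c(OCc4ccccc4)c3)CC2=O)ccc1OCc1ccccc1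
F2 | step 2 | (2S,5S)-2-[3,4-bis(benzyloxy)phenyl]-5-{(S)-[4-(benzyloxy)-3-methoxyphenyl](4,4,5,5-tetramethyl-1,3,2-dioxaborolan-2-yl)methyl}oxan-4-one | COc1cc([C@@H](B5OC(C)(C)C(C)(C)O5)[C@H]2CO[C@H](c3ccc(OCc4ccccc4)c(OCc4ccccc4)c3)CC2=O)ccc1OCc1ccccc1
F3 | step 6 | methyl (2S,3S,4R)-2-[3,4-bis(benzyloxy)phenyl]-4-{(S)-[4-(benzyloxy)-3-methoxyphenyl][(triethylsilyl)oxy]methyl}oxolane-3-carboxylate | COc1cc([C@@H](O[Si](CC)(CC)CC)[C@H]2CO[C@H](c3ccc(OCc4ccccc4)c(OCc4ccccc4)c3)[C@H]2C(=O)OC)ccc1OCc1ccccc1
F4 | step 6 | methyl (2S,3R,4R)-2-[3,4-bis(benzyloxy)phenyl]-4-{(S)-[4-(benzyloxy)-3-methoxyphenyl][(triethylsilyl)oxy]methyl}oxolane-3-carboxylate | COc1cc([C@@H](O[Si](CC)(CC)CC)[C@H]2CO[C@H](c3ccc(OCc4ccccc4)c(OCc4ccccc4)c3)[C@@H]2C(=O)OC)ccc1OCc1ccccc1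
F0 | step 7 | none | none
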